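**Retrosynthetic overview**
1. Target 21 comes from bis-silyl ether 20 by fluoride desilylation; no ring is formed at any stage, the arene is carried in from methylhydroquinone.
2. The C8–C9 bond joins allylic bromide 17 (aryl, C1–C8) to hydroxy allyl sulfone 4 (C9–C16); the sulfone is then removed.
3. Both stereogenic C–O bonds are made by one new reaction, a ligand-controlled palladium-catalysed 1,4-diacetoxylation of a 1,3-diene: ocimene gives C12–O, triene 14 gives C5–OAc, which is the acetate the target keeps.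
4. Triene 14 comes from allylic acetate 11 and the dienylalane of 2-methylbut-1-en-3-yne (alkenyl–allyl coupling).
5. Acetate 11 comes from ortho-C-allylation of monosilylated methylhydroquinone 6 with the isoprene-derived chloroacetate 8.

Assumption: ocimene is used as the commercial (E)-β isomer, and in the two new palladium steps the ligand antipode that gives the drawn configuration is taken (the sense of induction has to be fixed by screening).
Abbreviation: Ar = 2-[(tert-butyldimethylsilyl)oxy]-3-methyl-5-[(triisopropylsilyl)oxy]phenyl; chain positions C1–C16 are counted from the aryl-bearing carbon.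

**Step 1**
Reactants: 1 (3E)-3,7-dimethylocta-1,3,6-triene ((E)-β-ocimene)
Product: 2 (2E,4R)-3,7-dimethylocta-2,6-diene-1,4-diyl diacetate
Conditions: Pd(OCOCF3)2 (5 mol %), i-Pr-SPRIX (6 mol %, antipode giving 4R), p-benzoquinone (1.5 equiv), LiOAc, AcOH–acetone, 0 °C to rt
Reagents that add atoms: acetic acid, CC(=O)O
Why: Proposed new method: an enantioselective form of the Bäckvall 1,4-diacetoxylation (closest known reaction: the racemic Pd(OAc)2/p-benzoquinone 1,4-diacetoxylation of acyclic 1,3-dienes) in which cationic divalent palladium, held by the rigid and oxidation-stable spiro bis(isoxazoline), binds one face of the conjugated diene in preference to the isolated alkene, external acetate adds anti to give a π-allyl, and the second acetate is delivered to the other terminus of the quinone-activated complex, so the C4–O stereocentre forms under ligand control whichever terminus reacts first and the bulky CH(OAc)R group sits syn to give the E alkene.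

**Step 2**
Reactants: 2 (2E,4R)-3,7-dimethylocta-2,6-diene-1,4-diyl diacetate
Product: 3 (2E,4R)-3,7-dimethyl-1-(phenylsulfonyl)octa-2,6-dien-4-yl acetate
Conditions: PhSO2Na (1.05 equiv), Pd(PPh3)4 (3 mol %), THF–DMF, rt
Reagents that add atoms: sodium benzenesulfinate, [Na+].[O-]S(=O)c1ccccc1
Why: Tsuji–Trost allylic sulfonylation: zerovalent palladium ionises the unhindered primary allylic acetate and the soft S-nucleophile attacks the CH2 terminus, leaving the hindered secondary acetate and its stereocentre untouched.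

**Step 3**
Reactants: 3 (2E,4R)-3,7-dimethyl-1-(phenylsulfonyl)octa-2,6-dien-4-yl acetate
Product: 4 (2E,4R)-3,7-dimethyl-1-(phenylsulfonyl)octa-2,6-dien-4-ol
Conditions: K2CO3 (0.2 equiv), MeOH, 0 °C
Reagents that add atoms: none
Why: Base-catalysed transesterification (methanolysis) removes the acetate; carbonate is too weak to deprotonate the α-sulfonyl CH2, so no elimination occurs and the stereocentre is not touched.

**Step 4**
Reactants: 5 2-methylbenzene-1,4-diol (methylhydroquinone)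
Product: 6 2-methyl-4-[(triisopropylsilyl)oxy]phenol
Conditions: TIPSCl (1.0 equiv), imidazole, DMF, 0 °C
Reagents that add atoms: chlorotriisopropylsilane, CC(C)[Si](Cl)(C(C)C)C(C)C
Why: Selective monosilylation: the bulky silyl chloride takes the unhindered 4-OH, the 1-OH being shielded by the ortho methyl group.

**Step 5**
Reactants: 7 2-methylbuta-1,3-diene (isoprene)
Product: 8 (2E)-4-chloro-2-methylbut-2-en-1-yl acetate
Conditions: Pd(OAc)2 (2 mol %), p-benzoquinone, LiCl, LiOAc, AcOH–pentane, rt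
Reagents that add atoms: acetic acid, CC(=O)O; lithium chloride, [Li+].[Cl-]
Why: Bäckvall 1,4-acetoxychlorination: acetate enters at the CH2 next to the methyl-bearing carbon and chloride opens the π-allyl at the unsubstituted terminus, E isomer predominating (regiochemistry as I recall it for isoprene; confirm on the first run).

**Step 6**
Reactants: 6 2-methyl-4-[(triisopropylsilyl)oxy]phenol; 8 (2E)-4-chloro-2-methylbut-2-en-1-yl acetate
Product: 11 (2E)-4-Ar-2-methylbut-2-en-1-yl acetate, via sodium phenoxide 9 (not isolated), via ortho-allylphenol 10 (not isolated)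
Conditions: NaH (1.0 equiv), toluene, 0 °C; 8, rt to 50 °C; then TBSCl, imidazole, DMF, 40 °C
Reagents that add atoms: tert-butylchlorodimethylsilane, CC(C)(C)[Si](C)(C)Cl
Why: Phenoxide ortho-C-allylation: the tight sodium ion pair in toluene alkylates at the only free ortho carbon by SN2 at the primary allylic chloride (E geometry kept), and the hindered phenol is then silylated.

**Step 7**
Reactants: 11 (2E)-4-Ar-2-methylbut-2-en-1-yl acetate; 12 2-methylbut-1-en-3-yne
Product: 14 (2E,5E)-1-Ar-3,7-dimethylocta-2,5,7-triene, via dienylalane 13 (not isolated)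
Conditions: 12, i-Bu2AlH, hexane, 50 °C; then 11, Pd(PPh3)4 (5 mol %), THF, rt
Reagents that add atoms: none
Why: Syn hydroalumination gives the (E)-dienylalane, and Negishi alkenyl–allyl coupling joins it to the less hindered CH2 terminus of the π-allyl from 11 with retention of both alkene geometries.

**Step 8**
Reactants: 14 (2E,5E)-1-Ar-3,7-dimethylocta-2,5,7-triene
Product: 15 (2E,4S,6E)-8-Ar-2,6-dimethylocta-2,6-diene-1,4-diyl diacetate
Conditions: Pd(OCOCF3)2 (5 mol %), i-Pr-SPRIX (6 mol %, antipode giving 4S), p-benzoquinone (1.5 equiv), LiOAc, AcOH–acetone, 0 °C to rt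
Reagents that add atoms: acetic acid, CC(=O)O
Why: Proposed new method: second use of the ligand-controlled 1,4-diacetoxylation of step 1 (closest known reaction: racemic Bäckvall 1,4-diacetoxylation of acyclic dienes), in which only the conjugated diene is oxidised, one acetate adds to the terminal CH2 and the other to C4 of the face-defined π-allyl (either order gives the same 1,4-diacetate), setting 4S and placing there the acetate that the target keeps.

**Step 9**
Reactants: 15 (2E,4S,6E)-8-Ar-2,6-dimethylocta-2,6-diene-1,4-diyl diacetate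
Product: 16 (2E,4S,6E)-8-Ar-1-hydroxy-2,6-dimethylocta-2,6-dien-4-yl acetate
Conditions: Novozym 435 (immobilised Candida antarctica lipase B), n-BuOH, MTBE, 30 °C
Reagents that add atoms: none
Why: Lipase-catalysed regioselective alcoholysis cleaves the unhindered primary acetate far faster than the secondary acetate flanked by two large groups, and no acyl migration is possible across the E alkene.

**Step 10**
Reactants: 16 (2E,4S,6E)-8-Ar-1-hydroxy-2,6-dimethylocta-2,6-dien-4-yl acetate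
Product: 17 (2E,4S,6E)-8-Ar-1-bromo-2,6-dimethylocta-2,6-dien-4-yl acetate
Conditions: CBr4, PPh3, CH2Cl2, −20 °C
Reagents that add atoms: carbon tetrabromide, BrC(Br)(Br)Br
Why: Appel bromination, SN2 at the primary allylic carbon under neutral conditions that leave the allylic acetate and silyl ethers intact.

**Step 11**
Reactants: 4 (2E,4R)-3,7-dimethyl-1-(phenylsulfonyl)octa-2,6-dien-4-ol; 17 (2E,4S,6E)-8-Ar-1-bromo-2,6-dimethylocta-2,6-dien-4-yl acetate
Product: 19 (2E,5S,6E,10E,12R)-1-Ar-12-hydroxy-3,7,11,15-tetramethyl-9-(phenylsulfonyl)hexadeca-2,6,10,14-tetraen-5-yl acetate (both C9 epimers), via dilithio dianion 18 (not isolated)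
Conditions: 4, n-BuLi (2.05 equiv), THF–DMPU, −78 °C; then 17, −78 to −40 °C; AcOH quench at −78 °C
Reagents that add atoms: none
Why: Allyl sulfone alkylation (Julia/Biellmann-type coupling): the α-sulfonyl carbanion attacks the primary allylic bromide at its α-carbon to form C8–C9, the lithium alkoxide cannot leave so no diene forms, and at −78 °C the acetate is not attacked.

**Step 12**
Reactants: 19 (2E,5S,6E,10E,12R)-1-Ar-12-hydroxy-3,7,11,15-tetramethyl-9-(phenylsulfonyl)hexadeca-2,6,10,14-tetraen-5-yl acetate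
Product: 20 (2E,5S,6E,10E,12R)-1-Ar-12-hydroxy-3,7,11,15-tetramethylhexadeca-2,6,10,14-tetraen-5-yl acetate
Conditions: Na(Hg) (6 %), Na2HPO4, MeOH–THF, −20 °C
Reagents that add atoms: none
Why: Dissolving-metal reductive desulfonylation: electron transfer expels sulfinate and the allyl anion is protonated at the less substituted carbon, keeping the trisubstituted E alkene, while the phosphate buffer protects the acetate.

**Step 13**
Reactants: 20 (2E,5S,6E,10E,12R)-1-Ar-12-hydroxy-3,7,11,15-tetramethylhexadeca-2,6,10,14-tetraen-5-yl acetate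
Product: 21 (2E,5S,6E,10E,12R)-1-(2,5-dihydroxy-3-methylphenyl)-12-hydroxy-3,7,11,15-tetramethylhexadeca-2,6,10,14-tetraen-5-yl acetate
Conditions: TBAF, AcOH, THF, 0 °C, argon
Reagents that add atoms: none
Why: Fluoride-mediated desilylation of both aryl silyl ethers; the acetic acid buffer keeps the hydroquinone protonated, so the secondary acetate and the allylic alcohol are untouched.

**Compound list**
1 | (3E)-3,7-dimethylocta-1,3,6-triene ((E)-β-ocimene) | C=C/C(C)=C/CC=C(C)C | starting material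
2 | (2E,4R)-3,7-dimethylocta-2,6-diene-1,4-diyl diacetate | CC(=O)OC/C=C(\C)[C@H](OC(C)=O)CC=C(C)C | intermediate
3 | (2E,4R)-3,7-dimethyl-1-(phenylsulfonyl)octa-2,6-dien-4-yl acetate | O=S(=O)(C/C=C(\C)[C@H](OC(C)=O)CC=C(C)C)c1ccccc1 | intermediate
4 | (2E,4R)-3,7-dimethyl-1-(phenylsulfonyl)octa-2,6-dien-4-ol | O=S(=O)(C/C=C(\C)[C@H](O)CC=C(C)C)c1ccccc1 | intermediate
5 | 2-methylbenzene-1,4-diol | Cc1cc(O)ccc1O | starting material
6 | 2-methyl-4-[(triisopropylsilyl)oxy]phenol | Cc1cc(O[Si](C(C)C)(C(C)C)C(C)C)ccc1O | intermediate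
7 | 2-methylbuta-1,3-diene | C=CC(C)=C | starting material
8 | (2E)-4-chloro-2-methylbut-2-en-1-yl acetate | CC(=O)OC/C(C)=C/CCl | intermediate
9 | sodium 2-methyl-4-[(triisopropylsilyl)oxy]phenoxide | Cc1cc(O[Si](C(C)C)(C(C)C)C(C)C)ccc1[O-].[Na+] | intermediate (not isolated)
10 | (2E)-4-[2-hydroxy-3-methyl-5-[(triisopropylsilyl)oxy]phenyl]-2-methylbut-2-en-1-yl acetate | CC(=O)OC/C(C)=C/Cc1cc(O[Si](C(C)C)(C(C)C)C(C)C)cc(C)c1O | intermediate (not isolated)
11 | (2E)-4-Ar-2-methylbut-2-en-1-yl acetate | CC(=O)OC/C(C)=C/Cc1cc(O[Si](C(C)C)(C(C)C)C(C)C)cc(C)c1O[Si](C)(C)C(C)(C)C | intermediate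
12 | 2-methylbut-1-en-3-yne | C=C(C)C#C | starting material
13 | diisobutyl[(1E)-3-methylbuta-1,3-dien-1-yl]alane | C=C(C)/C=C/[Al](CC(C)C)CC(C)C | intermediate (not isolated)
14 | (2E,5E)-1-Ar-3,7-dimethylocta-2,5,7-triene | C=C(C)/C=C/C/C(C)=C/Cc1cc(O[Si](C(C)C)(C(C)C)C(C)C)cc(C)c1O[Si](C)(C)C(C)(C)C | intermediate
15 | (2E,4S,6E)-8-Ar-2,6-dimethylocta-2,6-diene-1,4-diyl diacetate | CC(=O)O[C@H](/C=C(\C)COC(C)=O)C/C(C)=C/Cc1cc(O[Si](C(C)C)(C(C)C)C(C)C)cc(C)c1O[Si](C)(C)C(C)(C)C | intermediate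
16 | (2E,4S,6E)-8-Ar-1-hydroxy-2,6-dimethylocta-2,6-dien-4-yl acetate | CC(=O)O[C@H](/C=C(\C)CO)C/C(C)=C/Cc1cc(O[Si](C(C)C)(C(C)C)C(C)C)cc(C)c1O[Si](C)(C)C(C)(C)C | intermediate
17 | (2E,4S,6E)-8-Ar-1-bromo-2,6-dimethylocta-2,6-dien-4-yl acetate | CC(=O)O[C@H](/C=C(\C)CBr)C/C(C)=C/Cc1cc(O[Si](C(C)C)(C(C)C)C(C)C)cc(C)c1O[Si](C)(C)C(C)(C)C | intermediate
18 | dilithium salt of 4 (C4 alkoxide, C1 α-sulfonyl carbanion) | O=S(=O)([CH-]/C=C(\C)[C@H]([O-])CC=C(C)C)c1ccccc1.[Li+].[Li+] | intermediate (not isolated)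
19 | (2E,5S,6E,10E,12R)-1-Ar-12-hydroxy-3,7,11,15-tetramethyl-9-(phenylsulfonyl)hexadeca-2,6,10,14-tetraen-5-yl acetate (both C9 epimers) | CC(=O)O[C@H](/C=C(\C)CC(/C=C(\C)[C@H](O)CC=C(C)C)S(=O)(=O)c1ccccc1)C/C(C)=C/Cc1cc(O[Si](C(C)C)(C(C)C)C(C)C)cc(C)c1O[Si](C)(C)C(C)(C)C | intermediate
20 | (2E,5S,6E,10E,12R)-1-Ar-12-hydroxy-3,7,11,15-tetramethylhexadeca-2,6,10,14-tetraen-5-yl acetate | CC(=O)O[C@H](/C=C(\C)CC/C=C(\C)[C@H](O)CC=C(C)C)C/C(C)=C/Cc1cc(O[Si](C(C)C)(C(C)C)C(C)C)cc(C)c1O[Si](C)(C)C(C)(C)C | intermediate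
21 | (2E,5S,6E,10E,12R)-1-(2,5-dihydroxy-3-methylphenyl)-12-hydroxy-3,7,11,15-tetramethylhexadeca-2,6,10,14-tetraen-5-yl acetate | CC(=O)O[C@H](/C=C(\C)CC/C=C(\C)[C@H](O)CC=C(C)C)C/C(C)=C/Cc1cc(O)cc(C)c1O | target

**Step count**
Total: 13 steps. Longest linear sequence: 9 steps (5 → 6 → 11 → 14 → 15 → 16 → 17 → 19 → 20 → 21; steps 4, 6, 7, 8, 9, 10, 11, 12, 13).

**Three steps most likely to fail**

Step 1 (new enantioselective diacetoxylation of ocimene; the level and sense of induction are unproven, and the Pd-catalysed monosulfonylation that follows depends on it). The fallback uses known chemistry, sets out from 8 and comes back at 4, so steps 2 and 3 are skipped. Copper-catalysed coupling of 8 with 2-methylprop-1-enylmagnesium bromide (Li2CuCl4, THF, −30 °C) gives (2E)-2,6-dimethylhepta-2,5-dien-1-yl acetate F1. Methanolysis (K2CO3, MeOH) gives (2E)-2,6-dimethylhepta-2,5-dien-1-ol F2. Sharpless asymmetric epoxidation (Ti(OiPr)4, D-(−)-diethyl tartrate, t-BuOOH, 4 Å sieves, CH2Cl2, −20 °C) gives [(2R,3R)-2-methyl-3-(3-methylbut-2-en-1-yl)oxiran-2-yl]methanol F3. Parikh–Doering oxidation gives (2S,3R)-2-methyl-3-(3-methylbut-2-en-1-yl)oxirane-2-carbaldehyde F4. Wittig methylenation (Ph3P=CH2) gives (2R,3R)-2-ethenyl-2-methyl-3-(3-methylbut-2-en-1-yl)oxirane F5. Pd(PPh3)4 with PhSO2Na (THF–H2O) then adds sulfinate 1,4 to the vinyl epoxide and gives 4, whose carbinol centre is the untouched epoxide C–O bond.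

Step 8 (second use of the new method; here the stereocentre may be set in the π-allyl capture, and the electron-rich arene and the benzylic–allylic CH2 are also exposed to the oxidant). The fallback uses known chemistry, sets out from 14 and comes back at 15. The established ligand-free oxidation (Pd(OAc)2, LiOAc, p-benzoquinone, AcOH) gives racemic (2E,6E)-8-Ar-2,6-dimethylocta-2,6-diene-1,4-diyl diacetate F6. i-Bu2AlH at −78 °C gives racemic (2E,6E)-8-Ar-2,6-dimethylocta-2,6-diene-1,4-diol F7. Lipase-catalysed acetylation of the primary hydroxyl (Novozym 435, vinyl acetate) gives racemic (2E,6E)-8-Ar-4-hydroxy-2,6-dimethylocta-2,6-dien-1-yl acetate F8. MnO2 (kept cold and neutral to avoid conjugation of the skipped alkene) gives (2E,6E)-8-Ar-2,6-dimethyl-4-oxoocta-2,6-dien-1-yl acetate F9. Corey–Bakshi–Shibata reduction ((R)-Me-CBS oxazaborolidine, catecholborane, −78 °C) gives (2E,4S,6E)-8-Ar-4-hydroxy-2,6-dimethylocta-2,6-dien-1-yl acetate F10. Acetylation (Ac2O, pyridine, DMAP) returns 15.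

Step 12 (sodium amalgam may scramble the position or geometry of the C10 alkene, or attack the allylic acetate). The fallback defers the acetate so that a palladium–hydride desulfonylation can be used; it sets out from 19 and comes back at 21. Silylation of the C12 hydroxyl (TBSOTf, 2,6-lutidine) gives (2E,5S,6E,10E,12R)-1-Ar-12-[(tert-butyldimethylsilyl)oxy]-3,7,11,15-tetramethyl-9-(phenylsulfonyl)hexadeca-2,6,10,14-tetraen-5-yl acetate F11. i-Bu2AlH at −78 °C removes the acetate to give (2E,5S,6E,10E,12R)-1-Ar-12-[(tert-butyldimethylsilyl)oxy]-3,7,11,15-tetramethyl-9-(phenylsulfonyl)hexadeca-2,6,10,14-tetraen-5-ol F12. PdCl2(dppp) with LiBHEt3 (THF, 0 °C) delivers hydride to the less substituted allyl terminus and gives (2E,5S,6E,10E,12R)-1-Ar-12-[(tert-butyldimethylsilyl)oxy]-3,7,11,15-tetramethylhexadeca-2,6,10,14-tetraen-5-ol F13. Acetylation (Ac2O, DMAP, pyridine) gives (2E,5S,6E,10E,12R)-1-Ar-12-[(tert-butyldimethylsilyl)oxy]-3,7,11,15-tetramethylhexadeca-2,6,10,14-tetraen-5-yl acetate F14. TBAF/AcOH then removes all three silyl groups and gives 21.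

**Further compounds**
F1 | step 1 | (2E)-2,6-dimethylhepta-2,5-dien-1-yl acetate | CC(=O)OC/C(C)=C/CC=C(C)C
F2 | step 1 | (2E)-2,6-dimethylhepta-2,5-dien-1-ol | OC/C(C)=C/CC=C(C)C
F3 | step 1 | [(2R,3R)-2-methyl-3-(3-methylbut-2-en-1-yl)oxiran-2-yl]methanol | CC(C)=CC[C@@H]1[C@](C)(O1)CO
F4 | step 1 | (2S,3R)-2-methyl-3-(3-methylbut-2-en-1-yl)oxirane-2-carbaldehyde | CC(C)=CC[C@@H]1[C@](C)(O1)C=O
F5 | step 1 | (2R,3R)-2-ethenyl-2-methyl-3-(3-methylbut-2-en-1-yl)oxirane | CC(C)=CC[C@@H]1[C@](C)(O1)C=C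
F6 | step 8 | racemic (2E,6E)-8-Ar-2,6-dimethylocta-2,6-diene-1,4-diyl diacetate | CC(=O)OC(/C=C(\C)COC(C)=O)C/C(C)=C/Cc1cc(O[Si](C(C)C)(C(C)C)C(C)C)cc(C)c1O[Si](C)(C)C(C)(C)C
F7 | step 8 | racemic (2E,6E)-8-Ar-2,6-dimethylocta-2,6-diene-1,4-diol | OC(/C=C(\C)CO)C/C(C)=C/Cc1cc(O[Si](C(C)C)(C(C)C)C(C)C)cc(C)c1O[Si](C)(C)C(C)(C)C
F8 | step 8 | racemic (2E,6E)-8-Ar-4-hydroxy-2,6-dimethylocta-2,6-dien-1-yl acetate | OC(/C=C(\C)COC(C)=O)C/C(C)=C/Cc1cc(O[Si](C(C)C)(C(C)C)C(C)C)cc(C)c1O[Si](C)(C)C(C)(C)C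
F9 | step 8 | (2E,6E)-8-Ar-2,6-dimethyl-4-oxoocta-2,6-dien-1-yl acetate | O=C(/C=C(\C)COC(C)=O)C/C(C)=C/Cc1cc(O[Si](C(C)C)(C(C)C)C(C)C)cc(C)c1O[Si](C)(C)C(C)(C)C
F10 | step 8 | (2E,4S,6E)-8-Ar-4-hydroxy-2,6-dimethylocta-2,6-dien-1-yl acetate | O[C@H](/C=C(\C)COC(C)=O)C/C(C)=C/Cc1cc(O[Si](C(C)C)(C(C)C)C(C)C)cc(C)c1O[Si](C)(C)C(C)(C)C
F11 | step 12 | (2E,5S,6E,10E,12R)-1-Ar-12-[(tert-butyldimethylsilyl)oxy]-3,7,11,15-tetramethyl-9-(phenylsulfonyl)hexadeca-2,6,10,14-tetraen-5-yl acetate | CC(=O)O[C@H](/C=C(\C)CC(/C=C(\C)[C@H](O[Si](C)(C)C(C)(C)C)CC=C(C)C)S(=O)(=O)c1ccccc1)C/C(C)=C/Cc1cc(O[Si](C(C)C)(C(C)C)C(C)C)cc(C)c1O[Si](C)(C)C(C)(C)C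
F12 | step 12 | (2E,5S,6E,10E,12R)-1-Ar-12-[(tert-butyldimethylsilyl)oxy]-3,7,11,15-tetramethyl-9-(phenylsulfonyl)hexadeca-2,6,10,14-tetraen-5-ol | O[C@H](/C=C(\C)CC(/C=C(\C)[C@H](O[Si](C)(C)C(C)(C)C)CC=C(C)C)S(=O)(=O)c1ccccc1)C/C(C)=C/Cc1cc(O[Si](C(C)C)(C(C)C)C(C)C)cc(C)c1O[Si](C)(C)C(C)(C)C
F13 | step 12 | (2E,5S,6E,10E,12R)-1-Ar-12-[(tert-butyldimethylsilyl)oxy]-3,7,11,15-tetramethylhexadeca-2,6,10,14-tetraen-5-ol | O[C@H](/C=C(\C)CC/C=C(\C)[C@H](O[Si](C)(C)C(C)(C)C)CC=C(C)C)C/C(C)=C/Cc1cc(O[Si](C(C)C)(C(C)C)C(C)C)cc(C)c1O[Si](C)(C)C(C)(C)C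
F14 | step 12 | (2E,5S,6E,10E,12R)-1-Ar-12-[(tert-butyldimethylsilyl)oxy]-3,7,11,15-tetramethylhexadeca-2,6,10,14-tetraen-5-yl acetate | CC(=O)O[C@H](/C=C(\C)CC/C=C(\C)[C@H](O[Si](C)(C)C(C)(C)C)CC=C(C)C)C/C(C)=C/Cc1cc(O[Si](C(C)C)(C(C)C)C(C)C)cc(C)c1O[Si](C)(C)C(C)(C)C
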